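A flask cannot begin more chains than it has initiator, taking one chain to each initiator spent. At a given share of the monomer in chains, that gives a lower limit for the average length (the number-average degree of polymerisation) in east and north-west.

the same everywhere: free monomer 0.050 M

| flask | initiator | remark | time |
|---|---|---|---|
| larch | 1.7 mM | run made earlier |  |
| elm | 3.6 mM | run made earlier |  |
| east | 2.5 mM |  | 20 h |
| north-west | 5.0 mM |  | 20 h |

| run | time / h | monomer in chains / % | free monomer / % |
|---|---|---|---|
| larch | 1.50 | 52.8 | 44.9 |
| larch | 3.00 | 80.7 | 18.9 |
| larch | 6.00 | 90.1 | 9.3 |
| larch | 10.0 | 90.9 | 5.9 |
| larch | 20.0 | 92.5 | 4.3 |
| elm | 4.00 | 93.3 | 4.4 |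
| elm | 8.00 | 94.9 | 4.3 |
| elm | 12.0 | 94.9 | 3.7 |
| elm | 15.0 | 92.9 | 2.2 |
| elm | 20.0 | 95.4 | 3.6 |

(readings scatter by 1 percentage point)

- the average divides the monomer in chains by the number of chains begun, living and dead together
- the earlier runs do not show the number of chains; that part of a forecast is a guess

1. which of the two ends with the longer chains by the average number of monomer units in a chain (chains begun, living or dead) ("neither" if they lie within 10%) (east / north-west / neither)
2. average number of monomer units in a chain (chains begun, living or dead) at the end, east
3. average number of monomer units in a chain (chains begun, living or dead) at the end, north-west

First, what share of the charged monomer is in chains at 20 h? Larch reads 92.5% and elm 95.4%, so I take their mean, 94.0%, for east and north-west alike.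

Second, what length does that share allow? Multiplied by the monomer charged per initiator charged, it gives 18.8 for east and 9.39 for north-west. This product is the floor length: the length with the whole initiator charge spent. A flask's length is its floor divided by its spent share of initiator, which the readings do not show.

Third, which flask ends longer? East's floor is twice north-west's, so north-west overtakes east if its spent share falls below half of east's. I call east, with both lengths above their floors.

The forecast says east, with 20 for east and 10 for north-west, reasoning “If each initiator starts one chain”. Its values are estimates of the length itself, while I hold my smaller figures as floors.

East ends at 42.7 and north-west at 32.8, so east is longer.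

    free monomer + initiator → living end + monomer in chains (k = 0.00150 /M/s)
    free monomer + living end → monomer in chains + living end, rate k2*[living end]*[free monomer] (k = 0.600 /M/s)
    living end + monomer in chains → dead end (k = 0.00560 /M/s)

At 20 h east has spent 44.4% of its initiator and north-west 29.3%, and floor over spent share gives 42.3 and 32.0. A neighbour of east charged with 0.20 M of free monomer, its initiator unchanged, has 88.1% of that monomer in chains at 20.0 h, which makes a floor of 70.4. It has spent 96.8% of its initiator, so the reckoning gives 72.7, and the neighbour reads 72.8.

The readings are calculated with made-up constants, and the scatter is random.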